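**Retrosynthetic overview**

1. The target is reached by hydrogenolysis of its tetradeca-O-benzyl ether 19; the single gallate ester is put on early, on the only free hydroxyl of penta-O-benzyl-(−)-epigallocatechin, so no selective galloylation is needed at any stage.
2. Ring C of the lower unit is cut at C8a–O1 and at C4a–C4, and both bonds are made in one palladium/norbornene (Catellani-type) annulation of an aryl iodide (upper unit plus lower ring A) with a γ-iodo alcohol (lower C2–C3–C4 plus ring B).
3. Enabling feature: in ring A of the lower unit the oxygen-bearing C8a lies between C8 (already carrying C4 of the upper unit, the one ortho substituent this chemistry needs) and C4a (a free ortho C–H), and O1–C2–C3–C4 is a 1,3-hydroxy/alkyl-halide chain. No bond to C2 or C3 is made or broken, so a syn aldol array maps directly onto the 2,3-cis (epi) lower unit.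
4. The aryl iodide comes from (−)-epigallocatechin by phenol benzylation, esterification with 3,4,5-tris(benzyloxy)benzoic acid, DDQ activation of C4 and 4β-selective Friedel–Crafts arylation with 1,3-bis(benzyloxy)-5-iodobenzene; the γ-iodo alcohol comes from an Evans syn glycolate aldol with 3,4,5-tris(benzyloxy)benzaldehyde, reduction and iodination.
5. Ring order: the three rings of the upper flavan unit come intact from (−)-epigallocatechin and the galloyl ring from the benzoic acid; rings A and B of the lower unit enter as ready-made arenes; the lower pyran ring C is the only ring built, and it is built last.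

Key step: step 10

Remark: flavan numbering (O1, C2, C3, C4, C4a, C5–C8, C8a) is used, "upper" is the galloylated unit and "lower" the unit linked through C8; (−)-epigallocatechin, 3,4,5-tris(benzyloxy)benzoic acid, 5-iodoresorcinol, (S)-4-benzyloxazolidin-2-one, benzyloxyacetyl chloride and 3,4,5-tris(benzyloxy)benzaldehyde are taken as catalogue chemicals.

**Route**

Step 1
Reactants: 1 (−)-epigallocatechin (2R,3R)
Product: 2 5,7,3',4',5'-penta-O-benzyl-(−)-epigallocatechin (2R,3R)
Conditions: BnBr (5.5 equiv), K2CO3 (6 equiv), degassed DMF, 0 °C to rt, argon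
Reagents that add atoms: benzyl bromide BrCc1ccccc1
Why: Williamson etherification: K2CO3 deprotonates the five phenols but not the secondary aliphatic 3-hydroxyl, so only the phenols should be benzylated, and under these mild, oxygen-free conditions the 2R,3R centres of 1 are carried over unchanged.

Step 2
Reactants: 2 5,7,3',4',5'-penta-O-benzyl-(−)-epigallocatechin; 3 3,4,5-tris(benzyloxy)benzoic acid
Product: 4 octa-O-benzyl-(−)-epigallocatechin 3-O-gallate (2R,3R)
Conditions: 3 (1.5 equiv), DCC (1.6 equiv), DMAP (0.3 equiv), CH2Cl2, 0 °C to rt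
Reagents that add atoms: none
Why: Steglich esterification: DCC activates 3 as the O-acylisourea and DMAP transfers the acyl group to the 3-hydroxyl, the only free hydroxyl of 2, so the ester forms at one site by construction, and because the C3–O bond is not broken the configuration at C3 is kept.

Step 3
Reactants: 4 octa-O-benzyl-(−)-epigallocatechin 3-O-gallate
Product: 5 4β-(2-ethoxyethoxy)-octa-O-benzyl-EGCG (2α-aryl, 3α-galloyloxy, 4β-alkoxy)
Conditions: DDQ (2 equiv), 2-ethoxyethanol (5 equiv), CH2Cl2, rt
Reagents that add atoms: 2-ethoxyethanol CCOCCO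
Why: DDQ benzylic oxidation (oxidative C–H etherification): hydride abstraction from C4, activated by the three oxygens of ring A, gives a cation that the alcohol should trap on the β-face, anti to the 2-aryl and 3-O-galloyl groups, which sets C4 with the 3,4-trans relationship.

Step 4
Reactants: 6 5-iodoresorcinol (5-iodobenzene-1,3-diol)
Product: 7 1,3-bis(benzyloxy)-5-iodobenzene
Conditions: BnBr (2.4 equiv), K2CO3 (3 equiv), DMF, rt
Reagents that add atoms: benzyl bromide BrCc1ccccc1
Why: Williamson etherification of the two phenols, the aryl iodide being inert to K2CO3 and benzyl bromide.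

Step 5
Reactants: 5 4β-(2-ethoxyethoxy)-octa-O-benzyl-EGCG; 7 1,3-bis(benzyloxy)-5-iodobenzene
Product: 8 4β-[2,4-bis(benzyloxy)-6-iodophenyl]-octa-O-benzyl-EGCG (2α-aryl, 3α-galloyloxy, 4β-aryl)
Conditions: 5 added slowly to 7 (5 equiv) and TMSOTf (0.2 equiv), CH2Cl2, −40 to 0 °C
Reagents that add atoms: none
Why: Lewis-acid Friedel–Crafts arylation of the C4 benzylic cation (the bond-forming mode of interflavan couplings): the cation, shielded on the α-face by the 2-aryl group and the participating 3-O-galloyl carbonyl, should be attacked from the β-face (new C4 centre 3,4-trans) by the carbon of 7 that is para to one benzyloxy group and ortho to iodine, the carbon between the two ether oxygens being the least reactive site of a resorcinol diether, while the excess of 7 and the acid lability of any bond formed to a phloroglucinol-type ring should drain self-condensation products back to the cation.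

Step 6
Reactants: 9 (S)-4-benzyloxazolidin-2-one; 10 benzyloxyacetyl chloride
Product: 12 (S)-4-benzyl-3-[(benzyloxy)acetyl]oxazolidin-2-one, via lithium oxazolidinone salt 11 (not isolated)
Conditions: n-BuLi, THF, −78 °C; then 10, −78 to 0 °C
Reagents that add atoms: none
Why: N-acylation of the lithiated oxazolidinone by the acid chloride at low temperature, the standard way to load the Evans auxiliary, with the auxiliary stereocentre untouched.

Step 7
Reactants: 12 (S)-4-benzyl-3-[(benzyloxy)acetyl]oxazolidin-2-one; 13 3,4,5-tris(benzyloxy)benzaldehyde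
Product: 16 (S)-4-benzyl-3-{(2S,3R)-2-(benzyloxy)-3-hydroxy-3-[3,4,5-tris(benzyloxy)phenyl]propanoyl}oxazolidin-2-one, via dibutylboron Z-enolate 14 (not isolated), via dibutylboron aldolate 15 (not isolated)
Conditions: Bu2BOTf, Et3N, CH2Cl2, 0 °C; 13, −78 to 0 °C; then pH 7 buffer, MeOH, H2O2
Reagents that add atoms: none
Why: Evans syn aldol reaction: the Z boron enolate adds to the aldehyde through a chair Zimmerman–Traxler transition state on the enolate face away from the auxiliary benzyl group, which sets both new centres as the (2S,3R) syn glycolate adduct, the future C3 and C2 of the lower unit.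

Step 8
Reactants: 16 syn aldol adduct
Product: 17 (1R,2R)-2-(benzyloxy)-1-[3,4,5-tris(benzyloxy)phenyl]propane-1,3-diol
Conditions: LiBH4, THF, H2O (1 equiv), 0 °C
Reagents that add atoms: none
Why: Reductive cleavage of the N-acyl oxazolidinone with LiBH4 gives the primary alcohol and returns the auxiliary without touching the benzyl ethers or either stereocentre.

Step 9
Reactants: 17 (1R,2R)-diol
Product: 18 (1R,2S)-2-(benzyloxy)-3-iodo-1-[3,4,5-tris(benzyloxy)phenyl]propan-1-ol
Conditions: I2, PPh3, imidazole, toluene/MeCN, 0 °C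
Reagents that add atoms: iodine II
Why: Garegg–Samuelsson (Appel-type) iodination: the oxyphosphonium salt should form and be displaced by iodide much faster at the primary hydroxyl than at the hindered secondary benzylic one, so both centres are kept (the descriptor at C2 changes only because CH2I outranks the carbinol carbon).

Step 10
Reactants: 8 4β-[2,4-bis(benzyloxy)-6-iodophenyl]-octa-O-benzyl-EGCG; 18 (1R,2S)-γ-iodo alcohol (2 equiv)
Product: 19 tetradeca-O-benzyl ether of the target: octa-O-benzyl-EGCG-(4β→8)-3,5,7,3',4',5'-hexa-O-benzyl-(−)-epigallocatechin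
Conditions: Pd(OAc)2 (10 mol %), 2-dicyclohexylphosphino-2',6'-diisopropoxybiphenyl (20 mol %), norbornene (0.5 equiv), Cs2CO3 (3 equiv), 1,4-dioxane, 100 °C, argon
Reagents that add atoms: none
Why: Proposed new method: zerovalent palladium should insert into the C8a–I bond of 8, norbornene carbopalladation and C–H palladation at C4a (the only free ortho position) give an aryl–norbornyl palladacycle that is alkylated by the primary iodide of 18 through a tetravalent palladium intermediate (C4a–C4 bond), and, both ortho positions now being substituted, norbornene is expelled and the arylpalladium alkoxide (divalent palladium) formed with the benzylic hydroxyl reductively eliminates the C8a–O1 bond. The closest known reaction types are the palladium/norbornene annulation of aryl iodides with epoxides to 2,3-dihydrobenzofurans (ortho-alkylation then ipso C–O termination, one ring atom fewer) and the ortho-alkylation/ipso-amination of aryl iodides with bromoalkylamines to indolines and tetrahydroquinolines; the six-membered oxygen variant with a γ-iodo alcohol has no direct precedent. Ring C of the lower unit closes as a formal [3+3] annulation whose ring-closing event is C(aryl)–O reductive elimination from a seven-membered oxapalladacycle, a 6-exo-type closure of the tethered alkoxide onto C8a. No stereocentre is created: C2 and C3 of the lower unit come from the aldol of step 7 and keep their configuration because no bond to either is made or broken, so the syn array of 18 becomes the 2,3-cis (2R,3R) ring, and the three centres of the upper unit are not epimerisable under carbonate. The selectivities needed are 4→8 regiochemistry (fixed by the site of iodine, so no 4→6 isomer can form), mono-alkylation (secured by the C8 substituent, which blocks the second ortho position and triggers norbornene extrusion), ring closure through O1 and not O3 (O3 is a benzyl ether) and C–O reductive elimination over β-hydride loss (addressed by the bulky, electron-rich biaryl phosphine).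

Step 11
Reactants: 19 tetradeca-O-benzyl ether of the target
Product: 20 (−)-epigallocatechin 3-O-gallate-(4β→8)-(−)-epigallocatechin (target)
Conditions: H2 (1 atm), 20% Pd(OH)2 on carbon, THF/MeOH/H2O, rt; filtration, Sephadex LH-20
Reagents that add atoms: none
Why: Heterogeneous hydrogenolysis of all fourteen benzyl ethers under neutral conditions should leave the gallate ester, the acid-sensitive interflavan bond and all five stereocentres intact.

**Compound list**

1 | (−)-epigallocatechin (2R,3R) | O[C@@H]1Cc2c(O)cc(O)cc2O[C@@H]1c1cc(O)c(O)c(O)c1 | starting material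
2 | 5,7,3',4',5'-penta-O-benzyl-(−)-epigallocatechin (2R,3R) | O[C@@H]1Cc2c(OCc3ccccc3)cc(OCc3ccccc3)cc2O[C@@H]1c1cc(OCc2ccccc2)c(OCc2ccccc2)c(OCc2ccccc2)c1 | intermediate
3 | 3,4,5-tris(benzyloxy)benzoic acid | O=C(O)c1cc(OCc2ccccc2)c(OCc2ccccc2)c(OCc2ccccc2)c1 | starting material
4 | octa-O-benzyl-(−)-epigallocatechin 3-O-gallate (2R,3R) | O=C(O[C@@H]1Cc2c(OCc3ccccc3)cc(OCc3ccccc3)cc2O[C@@H]1c1cc(OCc2ccccc2)c(OCc2ccccc2)c(OCc2ccccc2)c1)c1cc(OCc2ccccc2)c(OCc2ccccc2)c(OCc2ccccc2)c1 | intermediate
5 | 4β-(2-ethoxyethoxy)-octa-O-benzyl-EGCG (2α-aryl, 3α-galloyloxy, 4β-alkoxy) | O=C(O[C@@H]1[C@@H](OCCOCC)c2c(OCc3ccccc3)cc(OCc3ccccc3)cc2O[C@@H]1c1cc(OCc2ccccc2)c(OCc2ccccc2)c(OCc2ccccc2)c1)c1cc(OCc2ccccc2)c(OCc2ccccc2)c(OCc2ccccc2)c1 | intermediate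
6 | 5-iodoresorcinol | Oc1cc(O)cc(I)c1 | starting material
7 | 1,3-bis(benzyloxy)-5-iodobenzene | Ic1cc(OCc2ccccc2)cc(OCc2ccccc2)c1 | intermediate
8 | 4β-[2,4-bis(benzyloxy)-6-iodophenyl]-octa-O-benzyl-EGCG (2α-aryl, 3α-galloyloxy, 4β-aryl) | O=C(O[C@@H]1[C@@H](c2c(I)cc(OCc3ccccc3)cc2OCc2ccccc2)c2c(OCc3ccccc3)cc(OCc3ccccc3)cc2O[C@@H]1c1cc(OCc2ccccc2)c(OCc2ccccc2)c(OCc2ccccc2)c1)c1cc(OCc2ccccc2)c(OCc2ccccc2)c(OCc2ccccc2)c1 | intermediate
9 | (S)-4-benzyloxazolidin-2-one | O=C1OC[C@H](Cc2ccccc2)N1 | starting material
10 | benzyloxyacetyl chloride | O=C(Cl)COCc1ccccc1 | starting material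
11 | lithium salt of (S)-4-benzyloxazolidin-2-one | [Li]N1C(=O)OC[C@@H]1Cc1ccccc1 | intermediate
12 | (S)-4-benzyl-3-[(benzyloxy)acetyl]oxazolidin-2-one | O=C(COCc1ccccc1)N1C(=O)OC[C@@H]1Cc1ccccc1 | intermediate
13 | 3,4,5-tris(benzyloxy)benzaldehyde | O=Cc1cc(OCc2ccccc2)c(OCc2ccccc2)c(OCc2ccccc2)c1 | starting material
14 | dibutylboron Z-enolate of 12 | CCCCB(CCCC)O/C(=C\OCc1ccccc1)N1C(=O)OC[C@@H]1Cc1ccccc1 | intermediate
15 | dibutylboron aldolate of 16 | CCCCB(CCCC)O[C@H](c1cc(OCc2ccccc2)c(OCc2ccccc2)c(OCc2ccccc2)c1)[C@H](OCc1ccccc1)C(=O)N1C(=O)OC[C@@H]1Cc1ccccc1 | intermediate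
16 | (S)-4-benzyl-3-{(2S,3R)-2-(benzyloxy)-3-hydroxy-3-[3,4,5-tris(benzyloxy)phenyl]propanoyl}oxazolidin-2-one | O[C@H](c1cc(OCc2ccccc2)c(OCc2ccccc2)c(OCc2ccccc2)c1)[C@H](OCc1ccccc1)C(=O)N1C(=O)OC[C@@H]1Cc1ccccc1 | intermediate
17 | (1R,2R)-2-(benzyloxy)-1-[3,4,5-tris(benzyloxy)phenyl]propane-1,3-diol | O[C@H](c1cc(OCc2ccccc2)c(OCc2ccccc2)c(OCc2ccccc2)c1)[C@H](OCc1ccccc1)CO | intermediate
18 | (1R,2S)-2-(benzyloxy)-3-iodo-1-[3,4,5-tris(benzyloxy)phenyl]propan-1-ol | O[C@H](c1cc(OCc2ccccc2)c(OCc2ccccc2)c(OCc2ccccc2)c1)[C@H](OCc1ccccc1)CI | intermediate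
19 | octa-O-benzyl-EGCG-(4β→8)-3,5,7,3',4',5'-hexa-O-benzyl-(−)-epigallocatechin (upper 2α,3α,4β; lower 2R,3R, 2,3-cis) | O=C(O[C@@H]1[C@@H](c2c(OCc4ccccc4)cc(OCc4ccccc4)c3c2O[C@H](c2cc(OCc4ccccc4)c(OCc4ccccc4)c(OCc4ccccc4)c2)[C@H](OCc2ccccc2)C3)c2c(OCc3ccccc3)cc(OCc3ccccc3)cc2O[C@@H]1c1cc(OCc2ccccc2)c(OCc2ccccc2)c(OCc2ccccc2)c1)c1cc(OCc2ccccc2)c(OCc2ccccc2)c(OCc2ccccc2)c1 | intermediate
20 | (−)-epigallocatechin 3-O-gallate-(4β→8)-(−)-epigallocatechin, CNP0194932.2 (upper 2R,3R,4R; lower 2R,3R) | O=C(O[C@@H]1[C@@H](c2c(O)cc(O)c3c2O[C@H](c2cc(O)c(O)c(O)c2)[C@H](O)C3)c2c(O)cc(O)cc2O[C@@H]1c1cc(O)c(O)c(O)c1)c1cc(O)c(O)c(O)c1 | target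

**Step count and risks**

Total step count: 11. Longest linear sequence: 6 (steps 1, 2, 3, 5, 10, 11; the branch through steps 6, 7, 8, 9, 10, 11 is equally long).

Most likely to fail, first: step 10 (proposed new method). The palladacycle may be alkylated only sluggishly by a β-branched, β-oxygenated primary iodide. Carbonate may close 18 to an oxetane before it is used. The benzylic palladium alkoxide may lose a β-hydride (reduction of the aryl–palladium bond, oxidation of the carbinol) instead of undergoing C–O reductive elimination. The fallback uses only known chemistry, sets out from 2 and 5, and comes back at 19; it gives up the late ring closure and brings the lower unit in with its pyran ring already formed. Benzylation of the 3-hydroxyl of 2 (NaH, BnBr, DMF, 0 °C) should give 3,5,7,3',4',5'-hexa-O-benzyl-(−)-epigallocatechin F1. TMSOTf-mediated interflavan Friedel–Crafts coupling of 5 with F1 (4 equiv, CH2Cl2, −78 °C) should then give 19; the 4→8 isomer is expected to predominate over 4→6, and the excess of F1 is recovered.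

Second: step 5. The C4 cation may be captured by the benzylated ring A of 5 or of 8 (self-condensation to oligomers) faster than by the weakly nucleophilic, hindered iodoarene, and a minor share may attack the carbon between the two benzyloxy groups. The fallback sets out from 5 and comes back at 20; it blocks the nucleophilic ring A carbon with a temporary bromine that leaves in the final hydrogenolysis. NBS (CH2Cl2, −78 °C) should convert 5 into 8-bromo-4β-(2-ethoxyethoxy)-octa-O-benzyl-EGCG F2. BF3·OEt2-promoted coupling of F2 with 7 (CH2Cl2, −40 °C) should give 8-bromo-4β-[2,4-bis(benzyloxy)-6-iodophenyl]-octa-O-benzyl-EGCG F3 without self-condensation. Annulation of F3 with 18 under the conditions of step 10 should give the 8-bromo tetradeca-O-benzyl dimer F4, the hindered, electron-rich C–Br bond being expected to react far more slowly than C–I. Hydrogenolysis as in step 11 with Et3N (1.5 equiv) should remove bromine and benzyl groups together and give 20.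

Third: step 9. The electron-rich benzylic hydroxyl may be activated as an oxyphosphonium salt and ionise, with loss of the C1 configuration, elimination or substitution. The fallback sets out from 17 and comes back at 18. Selective sulfonylation of the primary hydroxyl (TsCl, pyridine, CH2Cl2, −20 °C) should give (2R,3R)-2-(benzyloxy)-3-hydroxy-3-[3,4,5-tris(benzyloxy)phenyl]propyl 4-methylbenzenesulfonate F5, and Finkelstein exchange (NaI, acetone, 50 °C) should give 18.

**Further compounds**

F1 | step 10 | 3,5,7,3',4',5'-hexa-O-benzyl-(−)-epigallocatechin (2R,3R) | c1ccccc1CO[C@@H]1Cc2c(OCc3ccccc3)cc(OCc3ccccc3)cc2O[C@@H]1c1cc(OCc2ccccc2)c(OCc2ccccc2)c(OCc2ccccc2)c1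
F2 | step 5 | 8-bromo-4β-(2-ethoxyethoxy)-octa-O-benzyl-EGCG (2α-aryl, 3α-galloyloxy, 4β-alkoxy) | O=C(O[C@@H]1[C@@H](OCCOCC)c2c(OCc3ccccc3)cc(OCc3ccccc3)c(Br)c2O[C@@H]1c1cc(OCc2ccccc2)c(OCc2ccccc2)c(OCc2ccccc2)c1)c1cc(OCc2ccccc2)c(OCc2ccccc2)c(OCc2ccccc2)c1
F3 | step 5 | 8-bromo-4β-[2,4-bis(benzyloxy)-6-iodophenyl]-octa-O-benzyl-EGCG (2α-aryl, 3α-galloyloxy, 4β-aryl) | O=C(O[C@@H]1[C@@H](c2c(I)cc(OCc3ccccc3)cc2OCc2ccccc2)c2c(OCc3ccccc3)cc(OCc3ccccc3)c(Br)c2O[C@@H]1c1cc(OCc2ccccc2)c(OCc2ccccc2)c(OCc2ccccc2)c1)c1cc(OCc2ccccc2)c(OCc2ccccc2)c(OCc2ccccc2)c1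
F4 | step 5 | 8-bromo derivative (upper unit) of the tetradeca-O-benzyl dimer 19 | O=C(O[C@@H]1[C@@H](c2c(OCc4ccccc4)cc(OCc4ccccc4)c3c2O[C@H](c2cc(OCc4ccccc4)c(OCc4ccccc4)c(OCc4ccccc4)c2)[C@H](OCc2ccccc2)C3)c2c(OCc3ccccc3)cc(OCc3ccccc3)c(Br)c2O[C@@H]1c1cc(OCc2ccccc2)c(OCc2ccccc2)c(OCc2ccccc2)c1)c1cc(OCc2ccccc2)c(OCc2ccccc2)c(OCc2ccccc2)c1
F5 | step 9 | (2R,3R)-2-(benzyloxy)-3-hydroxy-3-[3,4,5-tris(benzyloxy)phenyl]propyl 4-methylbenzenesulfonate | O[C@H](c1cc(OCc2ccccc2)c(OCc2ccccc2)c(OCc2ccccc2)c1)[C@H](OCc1ccccc1)COS(=O)(=O)c1ccc(C)cc1
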